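**Plan**

- Retrosynthesis: the seven phenolic hydroxyls are masked as benzyl ethers, cleaved last. The two CH2–aryl bonds joining the bridge carbons on the central phloroglucinol ring (ring A) to the two outer acetophenone rings (rings B) are then cut together.
- Enabling feature: each bridge carbon is a benzylic CH2 on ring A, and its partner is the one ring-B carbon lying between the two hydroxyl-bearing carbons. That carbon is the last free position of ring B and takes bromine, while the two free carbons of ring A take CH2Cl groups, so both ends are reached as electrophiles.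
- Forward, ring A: phloroglucinol is C-acylated with (R)-2-methylbutanoyl chloride, tri-O-benzylated and bis-chloromethylated.
- Forward, ring B: 2-methylphloroglucinol is C-acetylated, benzylated at its two less hindered hydroxyls, O-methylated at the remaining one and brominated. Two ring-B bromides are then joined to ring A in one nickel-catalysed reductive coupling, and hydrogenolysis frees the phenols; no ring is formed anywhere.
- Stereochemistry: the single stereocentre (R, alpha to the ring-A ketone) is bought with (R)-2-methylbutanoic acid and only has to survive; no later step uses strong base or hot acid.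

Key step: step 9

Assumption: (R)-2-methylbutanoic acid of high enantiomeric purity and 2-methylphloroglucinol are taken as purchasable, and the bis(benzylic chloride) of ring A is taken to be stable enough for rapid isolation and immediate use.

**Route**

Step 1
Reactants: 1 (R)-2-methylbutanoic acid
Product: 2 (R)-2-methylbutanoyl chloride
Conditions: (COCl)2, cat. DMF, CH2Cl2, 0 °C to rt; volatiles removed, used crude
Reagents that add atoms: oxalyl chloride, O=C(Cl)C(=O)Cl
Why: Acyl chloride formation through the Vilsmeier-type chloroiminium catalyst runs cold and without base, so neither a ketene nor an enol can form and the R configuration at C2 should be carried over unchanged.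

Step 2
Reactants: 2 (R)-2-methylbutanoyl chloride; 3 phloroglucinol (benzene-1,3,5-triol)
Product: 4 (R)-2-methyl-1-(2,4,6-trihydroxyphenyl)butan-1-one
Conditions: AlCl3 (4 equiv), PhNO2/CH2Cl2, 0 °C to rt; then ice, 1 M HCl
Reagents that add atoms: none
Why: Friedel–Crafts acylation of the threefold-activated ring stops after one acyl group because the aluminium-chelated ketone deactivates the ring, and the low temperature without base should keep the alpha stereocentre from enolising.

Step 3
Reactants: 4 (R)-2-methyl-1-(2,4,6-trihydroxyphenyl)butan-1-one
Product: 5 (R)-2-methyl-1-[2,4,6-tris(benzyloxy)phenyl]butan-1-one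
Conditions: BnBr (3.6 equiv), K2CO3, cat. Bu4NI, DMF, 50 °C
Reagents that add atoms: benzyl bromide, BrCc1ccccc1
Why: Threefold Williamson ether synthesis in which carbonate deprotonates only the phenols (the ketone alpha hydrogen is far less acidic), the polar aprotic solvent favours O- over C-benzylation, and excess benzyl bromide with gentle warming forces the last hydrogen-bonded hydroxyl to react.

Step 4
Reactants: 5 (R)-2-methyl-1-[2,4,6-tris(benzyloxy)phenyl]butan-1-one
Product: 6 (R)-1-[2,4,6-tris(benzyloxy)-3,5-bis(chloromethyl)phenyl]-2-methylbutan-1-one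
Conditions: MeOCH2Cl (6 equiv), ZnCl2 (0.2 equiv), CH2Cl2, 0 °C to rt; cold aqueous NaHCO3 wash, used at once
Reagents that add atoms: chloromethyl methyl ether, COCCl
Why: Blanc-type chloromethylation (electrophilic aromatic substitution by the methoxymethyl cation, then exchange of the benzylic methoxy group for chloride) should occur at the two remaining ring-A carbons, each ortho or para to three benzyloxy groups and far more nucleophilic than the phenyl rings of the benzyl ethers, while the weak Lewis acid ZnCl2 at low temperature should spare the ethers and the alpha stereocentre.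

Step 5
Reactants: 7 2-methylphloroglucinol (2-methylbenzene-1,3,5-triol)
Product: 8 1-(2,4,6-trihydroxy-3-methylphenyl)ethanone
Conditions: AcCl (1.05 equiv), AlCl3 (4 equiv), PhNO2/CH2Cl2, 0 °C to rt; then ice, 1 M HCl
Reagents that add atoms: acetyl chloride, CC(=O)Cl
Why: Friedel–Crafts acylation gives a single mono-ketone because the two free ring carbons are equivalent by symmetry and the chelated acetyl group deactivates the ring against a second acylation.

Step 6
Reactants: 8 1-(2,4,6-trihydroxy-3-methylphenyl)ethanone
Product: 9 1-[4,6-bis(benzyloxy)-2-hydroxy-3-methylphenyl]ethanone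
Conditions: BnBr (2.05 equiv), K2CO3 (2.2 equiv), DMF, rt
Reagents that add atoms: benzyl bromide, BrCc1ccccc1
Why: Williamson ether synthesis in which the hydroxyl para to the acetyl group (most acidic, not hydrogen-bonded) reacts first and, of the two ortho hydroxyls, the one next to the ring C–H reacts second, because the hydroxyl wedged between the C-methyl and acetyl groups is shielded and held in the hydrogen bond to the carbonyl.

Step 7
Reactants: 9 1-[4,6-bis(benzyloxy)-2-hydroxy-3-methylphenyl]ethanone
Product: 10 1-[4,6-bis(benzyloxy)-2-methoxy-3-methylphenyl]ethanone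
Conditions: MeI (3 equiv), K2CO3, DMF, 50 °C
Reagents that add atoms: iodomethane, CI
Why: Williamson methylation of the last, chelated phenol succeeds with the small electrophile in a dipolar aprotic solvent, and carbonate is too weak to enolise the acetyl group, so C-methylation of the ketone is not expected.

Step 8
Reactants: 10 1-[4,6-bis(benzyloxy)-2-methoxy-3-methylphenyl]ethanone
Product: 11 1-[2,4-bis(benzyloxy)-3-bromo-6-methoxy-5-methylphenyl]ethanone
Conditions: NBS (1.05 equiv), MeCN, 0 °C to rt, dark
Reagents that add atoms: N-bromosuccinimide, O=C1CCC(=O)N1Br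
Why: Electrophilic aromatic bromination can only enter at the single ring C–H, which is ortho to both benzyloxy groups and para to the methoxy group and is the carbon that will carry the bridge, while polar, dark conditions disfavour radical bromination at benzylic or alpha-keto positions.

Step 9
Reactants: 6 (R)-1-[2,4,6-tris(benzyloxy)-3,5-bis(chloromethyl)phenyl]-2-methylbutan-1-one; 11 1-[2,4-bis(benzyloxy)-3-bromo-6-methoxy-5-methylphenyl]ethanone (two equivalents consumed, three charged)
Product: 13 (R)-1-{2,4,6-tris(benzyloxy)-3,5-bis[3-acetyl-2,6-bis(benzyloxy)-4-methoxy-5-methylbenzyl]phenyl}-2-methylbutan-1-one (hepta-O-benzyl target), via mono-coupled benzylic chloride 12 (not isolated)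
Conditions: NiBr2(dme) (20 mol %), 4,4'-di-tert-butyl-2,2'-bipyridine (24 mol %), Zn powder (6 equiv), DMA, 40 °C; 11 charged first, 6 added in THF over 6 h
Reagents that add atoms: none
Why: Zinc reduces the nickel precatalyst to a zerovalent bipyridine complex that inserts into the C–Br bond of 11 to give a divalent arylnickel bromide, while a monovalent nickel halide abstracts chlorine from a CH2Cl group of 6 to release a benzylic radical stabilised by three flanking alkoxy groups; capture of this radical gives a trivalent aryl(benzyl)nickel species, reductive elimination forms the CH2–aryl bond, and zinc returns the nickel to its low-valent state. The closest known reaction type is the nickel-catalysed reductive cross-electrophile coupling of benzyl chlorides with aryl bromides to diarylmethanes, here run twice on one molecule through mono-coupled chloride 12. No ring is closed and no stereocentre is created, and since the medium is neither acidic nor basic the ketone alpha stereocentre of 6 and all benzyl ethers should pass unchanged. The step needs cross- over homo-coupling, which rests on the different activation modes of the two electrophiles (two-electron insertion at the aryl C–Br bond, halogen-atom abstraction at the benzylic C–Cl bond), on the excess of 11 and on keeping 6 dilute by slow addition; the two CH2Cl groups are meta to each other and cannot couple intramolecularly. Regiochemistry is fixed by the bromine, which sits on the one ring-B carbon between the two benzyloxy-bearing carbons, and the two flanking substituents are oxygen atoms, small enough for insertion and radical capture to stay feasible. Any benzylic zinc chloride formed by direct zinc insertion would transmetalate to the same arylnickel intermediate and give the same product.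

Step 10
Reactants: 13 hepta-O-benzyl target
Product: 14 (R)-1-{3,5-bis[(3-acetyl-2,6-dihydroxy-4-methoxy-5-methylphenyl)methyl]-2,4,6-trihydroxyphenyl}-2-methylbutan-1-one (CNP0201397.1)
Conditions: H2 (1 atm), 10% Pd/C, EtOAc/MeOH, rt
Reagents that add atoms: none
Why: Heterogeneous catalytic hydrogenolysis under neutral conditions cleaves only the seven aryl O–CH2Ph bonds, leaving the diarylmethane bridges, the methyl ethers, the hydrogen-bonded aryl ketones and the alpha stereocentre intact at ambient pressure and temperature.

**Compound list**

1 | (R)-2-methylbutanoic acid | CC[C@@H](C)C(=O)O | starting material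
2 | (R)-2-methylbutanoyl chloride | CC[C@@H](C)C(=O)Cl | intermediate
3 | phloroglucinol (benzene-1,3,5-triol) | Oc1cc(O)cc(O)c1 | starting material
4 | (R)-2-methyl-1-(2,4,6-trihydroxyphenyl)butan-1-one | CC[C@@H](C)C(=O)c1c(O)cc(O)cc1O | intermediate
5 | (R)-2-methyl-1-[2,4,6-tris(benzyloxy)phenyl]butan-1-one | CC[C@@H](C)C(=O)c1c(OCc2ccccc2)cc(OCc2ccccc2)cc1OCc1ccccc1 | intermediate
6 | (R)-1-[2,4,6-tris(benzyloxy)-3,5-bis(chloromethyl)phenyl]-2-methylbutan-1-one | CC[C@@H](C)C(=O)c1c(OCc2ccccc2)c(CCl)c(OCc2ccccc2)c(CCl)c1OCc1ccccc1 | intermediate
7 | 2-methylphloroglucinol (2-methylbenzene-1,3,5-triol) | Cc1c(O)cc(O)cc1O | starting material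
8 | 1-(2,4,6-trihydroxy-3-methylphenyl)ethanone | CC(=O)c1c(O)cc(O)c(C)c1O | intermediate
9 | 1-[4,6-bis(benzyloxy)-2-hydroxy-3-methylphenyl]ethanone | CC(=O)c1c(O)c(C)c(OCc2ccccc2)cc1OCc1ccccc1 | intermediate
10 | 1-[4,6-bis(benzyloxy)-2-methoxy-3-methylphenyl]ethanone | CC(=O)c1c(OC)c(C)c(OCc2ccccc2)cc1OCc1ccccc1 | intermediate
11 | 1-[2,4-bis(benzyloxy)-3-bromo-6-methoxy-5-methylphenyl]ethanone | CC(=O)c1c(OCc2ccccc2)c(Br)c(OCc2ccccc2)c(C)c1OC | intermediate
12 | (R)-1-{3-[3-acetyl-2,6-bis(benzyloxy)-4-methoxy-5-methylbenzyl]-2,4,6-tris(benzyloxy)-5-(chloromethyl)phenyl}-2-methylbutan-1-one (mono-coupled benzylic chloride, not isolated) | CC[C@@H](C)C(=O)c1c(OCc2ccccc2)c(CCl)c(OCc2ccccc2)c(Cc2c(OCc3ccccc3)c(C)c(OC)c(C(C)=O)c2OCc2ccccc2)c1OCc1ccccc1 | intermediate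
13 | (R)-1-{2,4,6-tris(benzyloxy)-3,5-bis[3-acetyl-2,6-bis(benzyloxy)-4-methoxy-5-methylbenzyl]phenyl}-2-methylbutan-1-one (hepta-O-benzyl target) | CC[C@@H](C)C(=O)c1c(OCc2ccccc2)c(Cc2c(OCc3ccccc3)c(C)c(OC)c(C(C)=O)c2OCc2ccccc2)c(OCc2ccccc2)c(Cc2c(OCc3ccccc3)c(C)c(OC)c(C(C)=O)c2OCc2ccccc2)c1OCc1ccccc1 | intermediate
14 | (R)-1-{3,5-bis[(3-acetyl-2,6-dihydroxy-4-methoxy-5-methylphenyl)methyl]-2,4,6-trihydroxyphenyl}-2-methylbutan-1-one (CNP0201397.1) | CC[C@@H](C)C(=O)c1c(O)c(Cc2c(O)c(C)c(OC)c(C(C)=O)c2O)c(O)c(Cc2c(O)c(C)c(OC)c(C(C)=O)c2O)c1O | target

**Step count and risks**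

Total steps: 10. Longest linear sequence: 6 steps (steps 1–4, 9, 10; the ring-B branch, steps 5–8, 9, 10, is equally long).

Steps most likely to fail:

1. Step 9. Insertion and radical capture at the aryl bromide flanked by two benzyloxy groups may be slow. The benzylic chloride could then be consumed by reductive homo-coupling into oligomers, by reduction of CH2Cl to CH3, or by reduction of C–Br to C–H, and the second arm may stall at the mono-coupled stage. The fallback separates the two activation events and moves to two-electron chemistry. Setting out from 6, zinc dust with LiCl in THF at 0 °C to rt would insert into both C–Cl bonds to give the bis(benzylic zinc chloride) F1. This would be joined to 11 in a Negishi coupling with Pd(OAc)2 and SPhos (dicyclohexyl(2',6'-dimethoxybiphenyl-2-yl)phosphine) in THF at rt to 50 °C, a ligand system established for aryl bromides with two ortho substituents. The same two CH2–aryl bonds form, and the route is rejoined at 13.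

2. Step 4. The hydrogen chloride and Lewis acid may strip benzyl ethers, and the first-formed, highly ionisable benzylic chloride may alkylate a still unsubstituted ring carbon of another molecule, giving diarylmethane oligomers and incomplete second chloromethylation. The fallback installs the two carbons at the aldehyde oxidation level before the phenols are protected. Setting out from 4, Rieche formylation (Cl2CHOMe, TiCl4, CH2Cl2, -20 to 0 °C, aqueous work-up) should give (R)-2,4,6-trihydroxy-5-(2-methylbutanoyl)benzene-1,3-dicarbaldehyde F2. Benzylation (BnBr, K2CO3, DMF, 60 °C) would give the tribenzyl ether dialdehyde F3. NaBH4 in THF/MeOH at 0 °C should reduce only the two aldehydes, since the doubly ortho-substituted, alpha-branched ketone is much slower, to give (R)-1-[2,4,6-tris(benzyloxy)-3,5-bis(hydroxymethyl)phenyl]-2-methylbutan-1-one F4. SOCl2 in CH2Cl2 at 0 °C converts the diol to the dichloride, rejoining the route at 6.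

3. Step 2. The alpha stereocentre may erode through enolisation of the acyl chloride–AlCl3 complex or of the aluminium-chelated product ketone, and some diacylation may occur. The enantiomeric purity of 4 would be checked by chiral HPLC before going on. The fallback forms the aryl–carbonyl bond by nucleophilic addition instead of electrophilic substitution and delivers the benzyl ethers at the same time. Setting out from 2, MeNHOMe·HCl and pyridine in CH2Cl2 at 0 °C give the Weinreb amide (R)-N-methoxy-N,2-dimethylbutanamide F5. Purchased 1,3,5-tris(benzyloxy)benzene F6 is brominated with NBS in CH2Cl2 at -20 °C to 2-bromo-1,3,5-tris(benzyloxy)benzene F7. Bromine–lithium exchange with n-BuLi in THF at -78 °C gives [2,4,6-tris(benzyloxy)phenyl]lithium F8, which is added to F5 at -78 °C. The stable chelated tetrahedral adduct prevents over-addition and enolisation and releases the ketone on NH4Cl quench, rejoining the route at 5 and bypassing steps 2 and 3.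

**Further compounds**

F1 | step 9 | (R)-1-[2,4,6-tris(benzyloxy)-3,5-bis(chlorozinciomethyl)phenyl]-2-methylbutan-1-one (bis(benzylic zinc chloride)) | CC[C@@H](C)C(=O)c1c(OCc2ccccc2)c(C[Zn]Cl)c(OCc2ccccc2)c(C[Zn]Cl)c1OCc1ccccc1
F2 | step 4 | (R)-2,4,6-trihydroxy-5-(2-methylbutanoyl)benzene-1,3-dicarbaldehyde | CC[C@@H](C)C(=O)c1c(O)c(C=O)c(O)c(C=O)c1O
F3 | step 4 | (R)-2,4,6-tris(benzyloxy)-5-(2-methylbutanoyl)benzene-1,3-dicarbaldehyde | CC[C@@H](C)C(=O)c1c(OCc2ccccc2)c(C=O)c(OCc2ccccc2)c(C=O)c1OCc1ccccc1
F4 | step 4 | (R)-1-[2,4,6-tris(benzyloxy)-3,5-bis(hydroxymethyl)phenyl]-2-methylbutan-1-one | CC[C@@H](C)C(=O)c1c(OCc2ccccc2)c(CO)c(OCc2ccccc2)c(CO)c1OCc1ccccc1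
F5 | step 2 | (R)-N-methoxy-N,2-dimethylbutanamide | CC[C@@H](C)C(=O)N(C)OC
F6 | step 2 | 1,3,5-tris(benzyloxy)benzene (purchased) | c1ccc(COc2cc(OCc3ccccc3)cc(OCc3ccccc3)c2)cc1
F7 | step 2 | 2-bromo-1,3,5-tris(benzyloxy)benzene | Brc1c(OCc2ccccc2)cc(OCc2ccccc2)cc1OCc1ccccc1
F8 | step 2 | [2,4,6-tris(benzyloxy)phenyl]lithium | [Li]c1c(OCc2ccccc2)cc(OCc2ccccc2)cc1OCc1ccccc1
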